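**Plan**
- Retrosynthesis: the aryl–C(=O) bond of the ketone is cut first (aryl Grignard reagent plus a C4 aldehyde that comes from a vinyl group), then O1–C2 and C3–C4 of the oxolane together in a [3+2] sense, and last the C2=C3 Knoevenagel bond of the acceptor.
- Enabling feature: with the ring numbered O1, C2 (aryl), C3 (CH2OH), C4 (aroyl), C5 (CH2), the unit O1–C5–C4 plus the exocyclic carbon on C4 is a ring-opened vinyl oxirane, and C2–C3 plus the hydroxymethyl carbon is an arylidene Meldrum's acid.
- Forward: Knoevenagel condensation, then the only ring (the oxolane) is closed by the palladium cycloaddition. The Meldrum's acid is cut down to the C3 ester, the vinyl group is cleaved to the aldehyde, the second aryl ring is added, and ester reduction, benzylic oxidation and debenzylation finish the route.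
- Stereochemistry: the chiral ligand sets C4 and, through the ring-closing transition state, C2 (cis to C4). C3 is set by base equilibration of the ester to the all-trans isomer, and C4 is secured again by equilibration once it is α to the ketone.

Key step: step 2

Remark: the ring locants O1, C2 (aryl carbon), C3, C4, C5 (CH2) are used for every oxolane below; where a systematic name numbers differently, both are given.
Remark: the ligand antipode in step 2 is the one that furnishes (1R,4S)-5, and the sense of induction is to be confirmed on the first run.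

**Step 1**
Reactants: 1 3-(benzyloxy)-4-methoxybenzaldehyde; 2 Meldrum's acid (2,2-dimethyl-1,3-dioxane-4,6-dione)
Product: 3 5-[3-(benzyloxy)-4-methoxybenzylidene]-2,2-dimethyl-1,3-dioxane-4,6-dione
Conditions: piperidine (5 mol%), AcOH (5 mol%), EtOH, rt; product filtered off
Reagents that add atoms: none
Why: Knoevenagel condensation of an aryl aldehyde with the strongly acidic methylene of Meldrum's acid is fast under amine/acid catalysis and is driven by precipitation of the arylidene product.

**Step 2**
Reactants: 3 the arylidene Meldrum's acid; 4 racemic 2-vinyloxirane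
Product: 5 (1R,4S)-1-[3-(benzyloxy)-4-methoxyphenyl]-4-ethenyl-8,8-dimethyl-2,7,9-trioxaspiro[4.5]decane-6,10-dione (oxolane locants: C2 R and C4 S; aryl cis to vinyl)
Conditions: Pd2(dba)3·CHCl3 (2.5 mol%), DACH-phenyl Trost ligand (7.5 mol%, the enantiomer that gives the (1R,4S) product), 4 Å molecular sieves, CH2Cl2, 0 °C to rt, Ar; 4 (1.5 equiv) added slowly; stopped at full conversion of 3
Reagents that add atoms: none
Why: Zerovalent palladium ionises racemic 4 to an alkoxide/π-allylpalladium zwitterion whose diastereomeric π-allyl forms interconvert by π–σ–π faster than they are trapped, so both enantiomers of 4 converge; the alkoxide adds reversibly to the benzylidene carbon of 3 (O1–C2) and the Meldrum's acid anion so formed attacks the internal allyl carbon (C3–C4). The closest known reaction type is the palladium-catalysed [3+2] cycloaddition of vinyl epoxides and vinylethylene carbonates with doubly activated alkenes, which has enantioselective variants. The oxolane closes in a 5-exo-trig sense on the π-allyl unit, whereas attack at the allyl terminus would be a 7-endo closure. C4 is controlled by the chiral ligand in the enantio-determining allylic alkylation, and C2 is controlled relative to C4 in the same transition state, because the reversible oxa-Michael step lets the adduct with aryl and vinyl both pseudo-equatorial (cis) cyclise preferentially. The step needs branched regioselectivity, trapping of a weakly nucleophilic palladium-bound alkoxide before the epoxide isomerises, and facial selectivity; the first is secured by the tether length, the second by the very high electrophilicity of the alkylidene Meldrum's acid, and the third by the ligand.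

**Step 3**
Reactants: 5 the spiro cycloadduct
Product: 8 methyl (2S,3S,4S)-2-[3-(benzyloxy)-4-methoxyphenyl]-4-ethenyloxolane-3-carboxylate, via malonic half-ester 6 (not isolated), via C3-epimeric methyl ester mixture 7 (not isolated)
Conditions: NaOMe (1.2 equiv), MeOH, 0 °C to rt; 1 M HCl to pH 3, extraction; DMSO, 120 °C; then NaOMe (0.3 equiv), MeOH, rt
Reagents that add atoms: sodium methoxide, C[O-].[Na+]
Why: Methoxide opens the spiro acylal at a carbonyl with loss of acetone, the malonic half-ester loses CO2 on heating (acylal alcoholysis followed by malonic acid decarboxylation), and reversible enolisation at C3 with NaOMe then places the ester trans to both the C2 aryl and the C4 vinyl group, the all-trans isomer being the thermodynamic one while C2 and C4 carry no acidifying group at this stage.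

**Step 4**
Reactants: 8 the all-trans vinyl ester
Product: 10 methyl (2S,3S,4S)-2-[3-(benzyloxy)-4-methoxyphenyl]-4-formyloxolane-3-carboxylate, via secondary ozonide 9 (not isolated)
Conditions: O3, CH2Cl2, −78 °C, Sudan Red 7B end-point; then PPh3 (1.2 equiv), −78 °C to rt
Reagents that add atoms: ozone, [O-][O+]=O
Why: Ozonolysis with reductive work-up cleaves the monosubstituted alkene much faster than ozone attacks the alkoxyarenes or benzyl ether when addition is stopped at the dye end-point, and the trans arrangement at the now enolisable C4 is also the thermodynamic one.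

**Step 5**
Reactants: 10 the aldehyde ester; 11 2-(benzyloxy)-4-bromo-1-methoxybenzene
Product: 13 methyl (2S,3S,4S)-2-[3-(benzyloxy)-4-methoxyphenyl]-4-{[3-(benzyloxy)-4-methoxyphenyl](hydroxy)methyl}oxolane-3-carboxylate (both carbinol epimers), via arylmagnesium bromide 12 (not isolated)
Conditions: 11, Mg turnings, THF, rt; this solution (1.2 equiv) added to 10, THF, −78 °C; sat. aq. NH4Cl at −78 °C
Reagents that add atoms: none
Why: Chemoselective Grignard 1,2-addition, since at −78 °C an aryl Grignard reagent adds to an aldehyde far faster than to a methyl ester; the carbinol centre is left unassigned because step 7 oxidises it.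

**Step 6**
Reactants: 13 the hydroxy ester
Product: 14 {(2S,3R,4S)-2-[3-(benzyloxy)-4-methoxyphenyl]-4-{[3-(benzyloxy)-4-methoxyphenyl](hydroxy)methyl}oxolan-3-yl}methanol (both carbinol epimers)
Conditions: LiAlH4 (2 equiv), THF, 0 °C; then H2O
Reagents that add atoms: none
Why: LiAlH4 reduction of the methyl ester to the primary alcohol, with the aryl benzyl ethers, the cyclic ether and the three ring stereocentres inert to hydride.

**Step 7**
Reactants: 14 the diol
Product: 15 [3-(benzyloxy)-4-methoxyphenyl]{(3S,4R,5S)-5-[3-(benzyloxy)-4-methoxyphenyl]-4-(hydroxymethyl)oxolan-3-yl}methanone (locants used here: C2 S, C3 R, C4 S; all-trans)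
Conditions: activated MnO2 (15 equiv), CH2Cl2, rt; filtration; then DBU (0.2 equiv), CH2Cl2, rt
Reagents that add atoms: none
Why: Activated MnO2 oxidises benzylic alcohols selectively, so the electron-rich secondary benzylic carbinol should give the aryl ketone while the unactivated primary alcohol is kept, and the DBU treatment equilibrates the now enolisable C4 to the thermodynamic 3,4-trans ketone.

**Step 8**
Reactants: 15 the dibenzyl keto alcohol
Product: 16 (3-hydroxy-4-methoxyphenyl)[(3S,4R,5S)-5-(3-hydroxy-4-methoxyphenyl)-4-(hydroxymethyl)oxolan-3-yl]methanone (locants used here: C2 S, C3 R, C4 S), CNP0234761.1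
Conditions: H2 (1 atm), 10% Pd/C, EtOAc, rt, stopped at the end-point
Reagents that add atoms: none
Why: Catalytic hydrogenolysis cleaves aryl benzyl ethers quickly in neutral EtOAc, conditions under which the electron-rich aryl ketone and the cyclic benzylic ether react only slowly.

**Compound list**
1 | 3-(benzyloxy)-4-methoxybenzaldehyde | COc1ccc(C=O)cc1OCc1ccccc1 | starting material
2 | Meldrum's acid (2,2-dimethyl-1,3-dioxane-4,6-dione) | CC1(C)OC(=O)CC(=O)O1 | starting material
3 | 5-[3-(benzyloxy)-4-methoxybenzylidene]-2,2-dimethyl-1,3-dioxane-4,6-dione | CC1(C)OC(=O)C(=Cc2ccc(OC)c(OCc3ccccc3)c2)C(=O)O1 | intermediate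
4 | racemic 2-vinyloxirane | C=CC1CO1 | starting material
5 | (1R,4S)-1-[3-(benzyloxy)-4-methoxyphenyl]-4-ethenyl-8,8-dimethyl-2,7,9-trioxaspiro[4.5]decane-6,10-dione | C=C[C@@H]1CO[C@H](c2ccc(OC)c(OCc3ccccc3)c2)C12C(=O)OC(C)(C)OC2=O | intermediate
6 | (2R,4S)-2-[3-(benzyloxy)-4-methoxyphenyl]-4-ethenyl-3-(methoxycarbonyl)oxolane-3-carboxylic acid, both C3 epimers | C=C[C@@H]1CO[C@H](c2ccc(OC)c(OCc3ccccc3)c2)C1(C(=O)OC)C(=O)O | intermediate
7 | methyl (2S,4S)-2-[3-(benzyloxy)-4-methoxyphenyl]-4-ethenyloxolane-3-carboxylate, C3 epimer mixture | C=C[C@@H]1CO[C@H](c2ccc(OC)c(OCc3ccccc3)c2)C1C(=O)OC | intermediate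
8 | methyl (2S,3S,4S)-2-[3-(benzyloxy)-4-methoxyphenyl]-4-ethenyloxolane-3-carboxylate | C=C[C@@H]1CO[C@H](c2ccc(OC)c(OCc3ccccc3)c2)[C@H]1C(=O)OC | intermediate
9 | methyl (2S,3S,4S)-2-[3-(benzyloxy)-4-methoxyphenyl]-4-(1,2,4-trioxolan-3-yl)oxolane-3-carboxylate, epimers at the trioxolane carbon | C1(OCOO1)[C@@H]2CO[C@H](c3ccc(OC)c(OCc4ccccc4)c3)[C@H]2C(=O)OC | intermediate
10 | methyl (2S,3S,4S)-2-[3-(benzyloxy)-4-methoxyphenyl]-4-formyloxolane-3-carboxylate | O=C[C@@H]1CO[C@H](c2ccc(OC)c(OCc3ccccc3)c2)[C@H]1C(=O)OC | intermediate
11 | 2-(benzyloxy)-4-bromo-1-methoxybenzene | COc1ccc(Br)cc1OCc1ccccc1 | starting material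
12 | [3-(benzyloxy)-4-methoxyphenyl]magnesium bromide | COc1ccc([Mg]Br)cc1OCc1ccccc1 | intermediate
13 | methyl (2S,3S,4S)-2-[3-(benzyloxy)-4-methoxyphenyl]-4-{[3-(benzyloxy)-4-methoxyphenyl](hydroxy)methyl}oxolane-3-carboxylate, both carbinol epimers | COc1ccc(C(O)[C@@H]2CO[C@H](c3ccc(OC)c(OCc4ccccc4)c3)[C@H]2C(=O)OC)cc1OCc1ccccc1 | intermediate
14 | {(2S,3R,4S)-2-[3-(benzyloxy)-4-methoxyphenyl]-4-{[3-(benzyloxy)-4-methoxyphenyl](hydroxy)methyl}oxolan-3-yl}methanol, both carbinol epimers | COc1ccc(C(O)[C@@H]2CO[C@H](c3ccc(OC)c(OCc4ccccc4)c3)[C@H]2CO)cc1OCc1ccccc1 | intermediate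
15 | [3-(benzyloxy)-4-methoxyphenyl]{(3S,4R,5S)-5-[3-(benzyloxy)-4-methoxyphenyl]-4-(hydroxymethyl)oxolan-3-yl}methanone | COc1ccc(C(=O)[C@@H]2CO[C@H](c3ccc(OC)c(OCc4ccccc4)c3)[C@H]2CO)cc1OCc1ccccc1 | intermediate
16 | (3-hydroxy-4-methoxyphenyl)[(3S,4R,5S)-5-(3-hydroxy-4-methoxyphenyl)-4-(hydroxymethyl)oxolan-3-yl]methanone | COc1ccc(C(=O)[C@@H]2CO[C@H](c3ccc(OC)c(O)c3)[C@H]2CO)cc1O | target

Total step count: 8. Longest linear sequence: 8 steps (1 to 16).

**Steps most likely to fail**

Step 2. Facial control at the π-allyl terminus may be insufficient, the epoxide may isomerise to crotonaldehyde before it is trapped, or re-ionisation of the allylic Meldrum's acid unit by the catalyst may erode the enantiomeric purity on long reaction times. The fallback sets out from 3 and generates the same zwitterion by decarboxylative ionisation of commercial 4-vinyl-1,3-dioxolan-2-one with Pd2(dba)3·CHCl3 and a BINOL-derived phosphoramidite in THF. No free epoxide is then present and a different ligand class sets C4. The sequence comes back to the route at 5 and makes no new compound (F0).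

Step 5. The basic Grignard reagent may enolise the α-branched aldehyde, attack the ester, or the magnesium alkoxide may lactonise on warming. The fallback sets out from 10 and transfers the aryl group from [3-(benzyloxy)-4-methoxyphenyl]boronic acid under rhodium catalysis (Rh(acac)(CO)2, tri-tert-butylphosphine, DME/H2O, rt). This is a non-basic 1,2-addition that tolerates esters. It comes back to the route at 13 and makes no new compound (F0).

Step 7. Oxidation of the hindered carbinol may stall on the MnO2 surface, or the primary alcohol may be over-oxidised. The fallback sets out from 14. TBSCl and imidazole in CH2Cl2 at 0 °C should silylate the primary hydroxyl selectively to give the primary tert-butyldimethylsilyl ether F1. Dess–Martin periodinane with NaHCO3 in CH2Cl2 then oxidises the free carbinol to the silyl-protected ketone F2. TBAF buffered with AcOH in THF removes the silyl group and comes back to the route at 15; the C4 equilibration with DBU is applied there as in step 7.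

**Further compounds**
F0 | step 2 | none | none
F0 | step 5 | none | none
F1 | step 7 | {(2S,3R,4S)-2-[3-(benzyloxy)-4-methoxyphenyl]-3-{[(tert-butyldimethylsilyl)oxy]methyl}oxolan-4-yl}[3-(benzyloxy)-4-methoxyphenyl]methanol, both carbinol epimers | COc1ccc(C(O)[C@@H]2CO[C@H](c3ccc(OC)c(OCc4ccccc4)c3)[C@H]2CO[Si](C)(C)C(C)(C)C)cc1OCc1ccccc1
F2 | step 7 | [3-(benzyloxy)-4-methoxyphenyl]{(3S,4R,5S)-5-[3-(benzyloxy)-4-methoxyphenyl]-4-{[(tert-butyldimethylsilyl)oxy]methyl}oxolan-3-yl}methanone | COc1ccc(C(=O)[C@@H]2CO[C@H](c3ccc(OC)c(OCc4ccccc4)c3)[C@H]2CO[Si](C)(C)C(C)(C)C)cc1OCc1ccccc1
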